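**Assumption:** the target has no stereocentres (it is achiral), so no enantio-control is needed. I also assume, following Liebeskind's squarate chemistry, that an organolithium adds to 3-alkyl-4-alkoxycyclobutenediones at the carbonyl next to the C–OR carbon.

**Retrosynthesis**
- Target ← acetylation of 2-hydroxy-3-isopropylnaphthoquinone ← hydrolysis of the 2-isopropoxy vinylogous ester.
- The quinone ring is the only ring formed. It comes from a Liebeskind–Moore ring expansion of a 4-aryl-4-hydroxycyclobutenone, followed by oxidation. The ArLi closes onto its one free ortho C–H, so the chain ends up peri to the carbonyl next to C–O.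
- Cyclobutenone ← 2-alkyl-3-methylphenyl-lithium + 3-isopropyl-4-isopropoxycyclobutenedione (from diisopropyl squarate + iPrLi).
- The aryl bromide carries the 4-methylpent-4-enyl chain on a crowded 1,2,3-arene. It comes from chemoselective NiH anti-Markovnikov hydroarylation of 2-methylpenta-1,4-diene with 1-bromo-2-iodo-3-methylbenzene (the new step).

---

**Step 1**
Reactants: 1 (2-bromo-6-methylaniline)
Product: 2 (1-bromo-2-iodo-3-methylbenzene)
Conditions: NaNO2, aq. H2SO4, 0 °C; then KI (aq), 0 °C → rt; Na2S2O3 workup
Reagents that add atoms: potassium iodide, [K+].[I-] (NaNO2 leaves no atoms in the product)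
Why: Sandmeyer iodination of the diazonium salt replaces NH2 with I, leaving a bromide and an iodide of very different reactivity.

**Step 2**
Reactants: 2 (1-bromo-2-iodo-3-methylbenzene) + 3 (2-methylpenta-1,4-diene, C=CCC(C)=C)
Product: 4 (1-bromo-3-methyl-2-(4-methylpent-4-en-1-yl)benzene)
Conditions: NiBr2·diglyme (10 mol%), 4,4'-di-tBu-bpy (12 mol%), (EtO)2MeSiH (2.5 equiv), K3PO4 (3 equiv), DMA, 25 °C, 16 h; diene 2.5 equiv, sealed vial
Reagents that add atoms: none (the silane supplies only H)
Why: Proposed new method: Ni–H generated from the silane inserts only into the unhindered monosubstituted alkene of the diene to give a primary alkyl–Ni species. Oxidative addition of the C–I bond (not C–Br) and C(sp3)–C(sp2) reductive elimination then give Ar–CH2CH2CH2C(Me)=CH2 with the 1,1-disubstituted alkene and the C–Br intact. The closest known reaction is NiH-catalysed anti-Markovnikov hydroarylation of terminal alkenes with aryl iodides. What is new here is an ortho,ortho-disubstituted aryl iodide bearing a second halide, and a diene partner that must react chemoselectively at one alkene. This step forms the key hindered aryl–chain bond.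

**Step 3**
Reactants: 5 (diisopropyl squarate, 3,4-diisopropoxycyclobut-3-ene-1,2-dione)
Product: 6 (3-isopropyl-4-isopropoxycyclobut-3-ene-1,2-dione)
Conditions: iPrLi (pentane), THF, −78 °C, 1 h; then TFAA, −78 °C → rt; aqueous NaHCO3 workup
Reagents that add atoms: isopropyllithium, CC(C)[Li]; water, O (supplies the new carbonyl oxygen; TFAA leaves no atoms)
Why: Liebeskind squarate transposition: 1,2-addition of iPrLi to a carbonyl, then ionisation of the tertiary trifluoroacetate and hydrolytic loss of one iPrO group, gives the 3-alkyl-4-alkoxy-dione.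

**Step 4**
Reactants: 4 (aryl bromide) + 6 (cyclobutenedione)
Product: 7 (4-aryl-4-hydroxy-2-isopropyl-3-isopropoxycyclobut-2-en-1-one; aryl = 3-methyl-2-(4-methylpent-4-enyl)phenyl)
Conditions: t-BuLi (2.0 equiv), THF, −78 °C, 20 min (Br/Li exchange); then ArLi added by cannula to 6 (1.2 equiv) in THF, −78 °C, 1 h; sat. NH4Cl
Reagents that add atoms: none
Why: Halogen–lithium exchange gives the aryllithium, which adds 1,2 to the more electrophilic carbonyl next to the C–OiPr carbon. The other carbonyl is a deactivated vinylogous-ester carbonyl, so the OiPr ends up next to the new carbinol carbon.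

**Step 5**
Reactants: 7 (cyclobutenone)
Product: 8 (2-isopropoxy-3-isopropyl-7-methyl-8-(4-methylpent-4-enyl)naphthalene-1,4-diol)
Conditions: p-xylene (0.02 M), BHT (1 mol%), 140 °C, sealed tube, Ar, 2 h
Reagents that add atoms: none
Why: Liebeskind–Moore rearrangement: 4π ring opening to the vinylketene, then 6π closure onto the only free ortho C–H of the aryl ring (the other ortho carbon carries the chain), then tautomerisation to the hydroquinone.

**Step 6**
Reactants: 8 (hydroquinone)
Product: 9 (2-isopropoxy-3-isopropyl-7-methyl-8-(4-methylpent-4-enyl)-1,4-naphthoquinone)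
Conditions: Ag2O (3 equiv), CH2Cl2, rt, 2 h
Reagents that add atoms: none
Why: Mild two-electron oxidation of the electron-rich naphthalenediol leaves the isolated alkene untouched.

**Step 7**
Reactants: 9 (2-isopropoxyquinone)
Product: 10 (2-hydroxy-3-isopropyl-7-methyl-8-(4-methylpent-4-enyl)-1,4-naphthoquinone)
Conditions: KOH (10 equiv), t-BuOH/H2O 4:1, 80 °C, 4 h; then 1 M HCl to pH 2
Reagents that add atoms: potassium hydroxide, [K+].[OH-] (hydroxide O is retained as C–OH)
Why: Hydroxide adds to the vinylogous-ester carbon (C2) and iPrO⁻ is expelled, giving the stable hydroxyquinone anion; these basic conditions spare the 1,1-disubstituted alkene.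

**Step 8**
Reactants: 10 (hydroxyquinone)
Product: 11 (acetylsalvipisone)
Conditions: Ac2O (3 equiv), pyridine (5 equiv), DMAP (5 mol%), CH2Cl2, 0 °C → rt, 2 h
Reagents that add atoms: acetic anhydride, CC(=O)OC(C)=O
Why: O-acylation of the acidic enolic OH gives the 2-acetoxy-1,4-quinone; no stereocentre is involved.

---

**Compound list**
1 | 2-bromo-6-methylaniline | Cc1cccc(Br)c1N | starting material
2 | 1-bromo-2-iodo-3-methylbenzene | Cc1cccc(Br)c1I | intermediate
3 | 2-methylpenta-1,4-diene | C=CCC(C)=C | starting material
4 | 1-bromo-3-methyl-2-(4-methylpent-4-enyl)benzene | Cc1cccc(Br)c1CCCC(C)=C | intermediate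
5 | diisopropyl squarate | CC(C)OC1=C(OC(C)C)C(=O)C1=O | starting material
6 | 3-isopropyl-4-isopropoxycyclobut-3-ene-1,2-dione | CC(C)OC1=C(C(C)C)C(=O)C1=O | intermediate
7 | 4-aryl-4-hydroxy-2-isopropyl-3-isopropoxycyclobutenone | CC(C)OC1=C(C(C)C)C(=O)C1(O)c1cccc(C)c1CCCC(C)=C | intermediate
8 | 2-isopropoxy-3-isopropyl-7-methyl-8-(4-methylpent-4-enyl)naphthalene-1,4-diol | CC(C)Oc1c(C(C)C)c(O)c2ccc(C)c(CCCC(C)=C)c2c1O | intermediate
9 | 2-isopropoxy-3-isopropyl-7-methyl-8-(4-methylpent-4-enyl)-1,4-naphthoquinone | CC(C)OC1=C(C(C)C)C(=O)c2ccc(C)c(CCCC(C)=C)c2C1=O | intermediate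
10 | 2-hydroxy-3-isopropyl-7-methyl-8-(4-methylpent-4-enyl)-1,4-naphthoquinone | CC(C)C1=C(O)C(=O)c2c(CCCC(C)=C)c(C)ccc2C1=O | intermediate
11 | acetylsalvipisone | C=C(C)CCCc1c(C)ccc2c1C(=O)C(OC(C)=O)=C(C(C)C)C2=O | target (no stereocentres)

**Step count:** 8 steps in total. The longest linear sequence is 7 steps (1 → 2 → 4 → 7 → 8 → 9 → 10 → 11); step 3 is a parallel branch.

**Three steps most likely to fail**
1. **Step 2 (proposed new NiH hydroarylation).** Risks are hydrodeiodination, Ni chain-walking toward the alkene, and slow oxidative addition at the hindered C–I bond.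
   - Fallback (known chemistry): hydroborate 3 with 9-BBN at the monosubstituted alkene. Then run a B-alkyl Suzuki coupling with 2 using Pd-PEPPSI-IPent and K3PO4 at the C–I bond (or do an I/Mg exchange and Cu-catalysed alkylation with 5-bromo-2-methylpent-1-ene). This replaces one-pot hydrometalation coupling with a pre-formed alkylborane or alkyl-Grignard.
2. **Step 5 (thermal ring expansion).** Risks are decomposition of the ketene, an intramolecular ketene–alkene pathway, or damage to the alkene at 140 °C.
   - Fallback: use a Dötz benzannulation instead. Convert ArLi from 4 to the aryl(methoxy)chromium carbene (Cr(CO)6, then Me3O⁺BF4⁻) and react it with iPrC≡COEt. Oxidise with CAN or Ag2O to the 2-ethoxyquinone, which enters the route at step 7 (hydrolysis as in step 7). This builds the ring by a different annulation.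
3. **Step 7 (hydrolysis of the hindered 2-isopropoxy vinylogous ester).** Risks are slow addition–elimination and quinone decomposition under hot hydroxide.
   - Fallback: cleave the isopropyl ether by Lewis-acid SN1 ionisation instead. Use BCl3 in CH2Cl2 at −78 → 0 °C, then aqueous workup and step 8. This replaces the addition–elimination mechanism with ionisation and loss of an isopropyl cation.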